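**Structural features**

The target is a flavanone: ring A, a phloroglucinol-type arene (C4a–C8a), is fused to the pyranone ring C, which carries the phenyl ring B at C2. Ring D, an N-methylpiperidine, is joined through its C2' to C6 of ring A, between the hydroxyls at C5 and C7. There are two stereocentres, C2 (S) in ring C and C2' (R) in ring D; they are not adjacent but separated by the whole of ring A, so neither can direct the other and each must be set independently. Both are fragile: C2 is lost when ring C opens to the 2'-hydroxychalcone (base, heat), and re-closure on the other ortho oxygen would move the piperidine from C6 to C8. C2' is a benzylic C–N bond on a trioxygenated arene that can ionise under acid or, from a free phenol, by retro-aza-Michael loss of the amine. The real difficulty is C2', a hindered benzylic amine carbon with no chiral-pool source, together with the 6- versus 8-regiochemistry of ring C on a ring A whose three oxygens start out equivalent. The key step exploits the position of C2' on C6 between O5 and O7: its cation is an ortho-quinone methide of ring A, which can be generated catalytically from a carbinol and captured by the tethered nitrogen inside a chiral ion pair.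

**Logic of the disconnections**

18 ⇒ 17. The O5–benzyl and O7–benzyl bonds are added retrosynthetically. The phenols must be masked through alkylation, hydride, Mitsunobu and anhydride chemistry, and benzyl can be removed without the base that opens ring C or the strong acid that ionises C2'–N. The gain is a ring A that is no longer nucleophilic and has no chalcone or quinone methide pathway. The demand is a hydrogenolysis that stops at the two aryl benzyl ethers and spares C2–O1, C2'–N and the C4 ketone.

17 ⇒ 15 (through 16). The C4–C4a bond is cut. In 15 ring A is symmetric about the O1···C6 axis, so acylation at either free position gives the same chromanone and the 6/8 question disappears. The gain is the loss of ring C, leaving an open-chain acid. The demand is an electrophilic closure mild enough not to ionise C2'–N or the benzylic C2–O1 ether, with the amine protonated so that it is not acylated.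

15 ⇒ 14 ⇒ 12 + 13. The ester C–O bond and then the O1–C2 bond are cut. C2 is available enantiopure in 13, and an etherification with inversion joins it to the phenol. The gain is convergence: two fragments, each with one stereocentre. The demand is a clean SN2 inversion at a secondary benzylic carbon without elimination, and an ester hydrolysis that does not expel the phenoxide by E1cB.

12 ⇒ 11 ⇒ 10 ⇒ 9. The O1–allyl bond is re-formed, N–CH3 is traced back to N–CO2CH3, and one O–benzyl bond is cut. The carbamate carbon is the N-methyl carbon at a higher oxidation level, so the group that makes nitrogen a neutral N–H nucleophile for the key step is not wasted. The allyl group keeps O1 distinct from O5 and O7. The demand is an order of events in which the last ortho phenol is capped before the nitrogen becomes basic, so that no free ortho-hydroxybenzylic amine can re-open, and a deallylation orthogonal to benzyl.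

9 ⇒ 7 (through 8). The N–C2' bond is cut; this is the only ring D bond made in the route and it creates C2'. The gain is large: ring D and its stereocentre are replaced by an acyclic chain on a racemic carbinol that is erased in the step. The demand is catalyst control over a planar methide carbon, which is why 7 carries exactly one free ortho hydroxyl (a single binding site for the acid) and a robust methyl carbamate as the N–H donor.

7 ⇒ 6 ⇒ 5 ⇒ 4. The carbinol C–H bond, the O–benzyl bond and the O–allyl bond are cut in turn. In 4 the carbonyl differentiates the three oxygens: the para hydroxyl is the most acidic and unchelated, and of the two chelated hydroxyls only the first is readily alkylated. The gain is a symmetric triol ketone. The demands are two regioselective alkylations and a reduction that does not trigger quinone methide formation.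

4 ⇒ 2 + 3, then 2 ⇒ 1. The aryl–acyl bond C6–C2' and the N–C(O) bond are cut. All ring positions of 3 are equivalent, and 1 supplies the five carbons and the nitrogen of ring D in the right order. The gain is two commodity starting materials. The demand is a carbamate that survives the Lewis acid acylation, which a methyl carbamate does.

**Other disconnections considered**

Alternative 1: The cut is O1–C8a of ring C. In the forward direction the (S)-configured secondary benzylic alcohol A1, whose ring A carries bromine at C8a, would be closed by intramolecular palladium-catalysed aryl etherification (Pd(OAc)2, 2-(di-tert-butylphosphino)-1,1'-binaphthyl, Cs2CO3) to the 4-silyloxyflavan A2. Desilylation, oxidation at C4 and debenzylation would follow.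
- In its favour: the new bond is made at the aryl carbon, so C2 is carried through untouched. This is better than the inversion of step 10, which can leak through elimination or ionisation. No strong acid comes near C2'–N, which is better than step 12. The carbonyl appears late, so the chalcone pathway is closed for most of the route, which is equal or better.
- Against it here: ring A must come from a bromoresorcinol rather than from symmetric 3. The three-carbon 1,3-dioxygenated chain has to be attached to a crowded arene and its carbinol centre set by a separate asymmetric step. Palladium alkoxides of secondary alcohols can undergo β-hydride elimination, and the tertiary amine can bind the metal. Two further steps (silyl removal, C4 oxidation beside an oxidisable amine) and a pair of C4 epimers are added.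
- Comparison: the alternative says nothing about C2', which must still be made by other means. It is better precedented mechanistically than step 6, it addresses the easier of the two stereocentres, and it is poorer in step economy (chain construction, coupling, desilylation and oxidation against steps 10–12).

Alternative 2: The cuts are C2'–C3' and N–C6' of ring D. In the forward direction a 4-chlorobutyl Grignard reagent would add to the (S)-N-tert-butanesulfinyl aldimine A3 through a six-membered magnesium-bridged transition state. Warming with KOtBu would then let the sulfinamide anion displace chloride to give the N-sulfinylpiperidine A4.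
- In its favour: this is established auxiliary chemistry, so on precedent it is better than step 6. The diastereomeric products can be purified to upgrade stereochemical purity, an advantage that a catalytic enantioselective step lacks. No labile quinone methide precursor is handled. Counting imine formation, addition–cyclisation, sulfinyl removal, N-methylation and conversion of C–Br into C–OH after the aldehyde is in hand, the path to the common phenol 12 is about equal in length to steps 1–9 or slightly shorter, which is a point for the alternative.
- Against it here: the chiral reagent is stoichiometric. The aldimine is doubly ortho-substituted, so addition should be slow, and the two ortho oxygens can chelate magnesium and disturb the closed transition state on which the sense and level of induction rest. The symmetric bromo aldehyde is not a commodity like 3. The bromide-to-phenol exchange adds a metal-catalysed step on a basic amine.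
- Comparison: both plans set C2' on a symmetric ring A precursor and both deliver O1 already differentiated (bromine there, allyl here). The alternative is the safer way to C2'. The chosen plan is preferred because it is catalytic, starts from cheaper materials, and turns the ortho-oxygen pattern, a liability for the Grignard addition, into the activating element.

Alternative 3: The cut is C4–C4a. In the forward direction the (S)-3-aryloxy-3-phenylpropanoic acid A5 would be converted by (CF3CO)2O into a mixed anhydride that acylates ring A ortho to the ether oxygen, giving the protected flavanone A6.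
- In its favour: ring A of A5 is symmetric, so there is no regiochemical question. C2 comes from a commercial enantiopure hydroxy ester. The reaction is well precedented on phloroglucinol ethers, so on precedent it is better than step 6.
- Against it here: a strong acid meets a benzylic C2'–N bond on a trialkoxyarene. The step creates neither ring D nor C2', which must be in place beforehand.
- Comparison: A5 and A6 are the same compounds as 15 and 17, and this closure is adopted as step 12 of the chosen plan. As a ring C tactic it is therefore the equal of the chosen plan. As the strategic focus it leaves the harder centre unsolved, which is why the weight of the plan is put on step 6.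

Key step: step 6

**Remarks and assumptions on the chemistry**

- Read from its SMILES string, the target is the (2S,2'R) isomer. The descriptors of all compounds were re-derived and none needed correction. Because the etherification of step 10 inverts, the hydroxy ester must be R.
- Two spectator groups of the key-step precursor were redesigned without changing its skeleton or the bond formed. The carbamate is a methyl rather than a benzyl ester, because a benzyl carbamate would not survive the Lewis acid acylation of step 2 and either ester is reduced to the same N-methyl group. One ortho oxygen is already a benzyl ether, which leaves a single free ortho hydroxyl.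
- Assumption: the sense of induction of the phosphoric acid in this new cyclisation cannot be predicted with confidence. Both enantiomers are commercially available; the acid used is assumed to be the one that proves to deliver the (R)-piperidine.

**Route**

Step 1
Reactants: 1 5-aminopentanoic acid
Product: 2 5-[(methoxycarbonyl)amino]pentanoic acid
Conditions: ClCO2Me, NaOH, H2O–dioxane, 0 °C → rt; then HCl, pH 2
Reagents that add atoms: methyl chloroformate, COC(=O)Cl
Why: Schotten–Baumann N-acylation of the amino acid salt; the methyl carbamate survives the Lewis acid of step 2 and its carbonyl carbon later becomes the N-methyl carbon.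

Step 2
Reactants: 2 5-[(methoxycarbonyl)amino]pentanoic acid; 3 phloroglucinol
Product: 4 methyl N-[5-oxo-5-(2,4,6-trihydroxyphenyl)pentyl]carbamate
Conditions: BF3·OEt2 (solvent), 70 °C; then aq. NaOAc
Reagents that add atoms: none
Why: Friedel–Crafts (Nencki-type) C-acylation of the very electron-rich arene by the BF3-activated free acid; the ring positions are equivalent, the first acyl group deactivates the ring against a second, and using the acid itself avoids an acid chloride that could lactamise onto the carbamate nitrogen.

Step 3
Reactants: 4 methyl N-[5-oxo-5-(2,4,6-trihydroxyphenyl)pentyl]carbamate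
Product: 5 methyl N-{5-[4-(allyloxy)-2,6-dihydroxyphenyl]-5-oxopentyl}carbamate
Conditions: allyl bromide (1.05 equiv), KHCO3, DMF, 40 °C
Reagents that add atoms: allyl bromide, C=CCBr
Why: Williamson etherification; the para hydroxyl is the most acidic and the only one not hydrogen-bonded to the ketone, so a weak base ionises and alkylates it selectively and marks the future O1.

Step 4
Reactants: 5 methyl N-{5-[4-(allyloxy)-2,6-dihydroxyphenyl]-5-oxopentyl}carbamate
Product: 6 methyl N-{5-[4-(allyloxy)-2-(benzyloxy)-6-hydroxyphenyl]-5-oxopentyl}carbamate
Conditions: BnBr (1.1 equiv), K2CO3, acetone, reflux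
Reagents that add atoms: benzyl bromide, BrCc1ccccc1
Why: Williamson etherification of one of the two equivalent chelated hydroxyls; the remaining hydroxyl then forms a single, stronger hydrogen bond to the carbonyl and resists alkylation, so the reaction should stop at the mono-benzyl ether.

Step 5
Reactants: 6 methyl N-{5-[4-(allyloxy)-2-(benzyloxy)-6-hydroxyphenyl]-5-oxopentyl}carbamate
Product: 7 methyl N-{5-[4-(allyloxy)-2-(benzyloxy)-6-hydroxyphenyl]-5-hydroxypentyl}carbamate (racemic carbinol)
Conditions: NaBH4, THF–MeOH, −10 → 0 °C; pH 7 phosphate buffer; dried and used at once
Reagents that add atoms: none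
Why: Borohydride reduction of the aryl ketone; the carbinol is racemic, which is of no consequence because this centre becomes planar in step 6, and cold, buffered handling keeps the labile ortho-hydroxybenzylic alcohol from ionising early.

Step 6
Reactants: 7 methyl N-{5-[4-(allyloxy)-2-(benzyloxy)-6-hydroxyphenyl]-5-hydroxypentyl}carbamate (racemic carbinol)
Product: 9 methyl (2R)-2-[4-(allyloxy)-2-(benzyloxy)-6-hydroxyphenyl]piperidine-1-carboxylate, via ortho-quinone methide 8 (not isolated)
Conditions: 3,3'-bis(2,4,6-triisopropylphenyl)-1,1'-binaphthyl-2,2'-diyl hydrogen phosphate (C50H57O4P, 10 mol %, whichever enantiomer leads to the 2R product), toluene (0.01 M), 5 Å molecular sieves, −30 °C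
Reagents that add atoms: none
Why: Proposed new method: the phosphoric acid protonates the benzylic hydroxyl of 7 and water leaves with electron push from the single free ortho hydroxyl (helped by the para allyloxy and ortho benzyloxy groups), giving ortho-quinone methide 8 hydrogen-bonded to the chiral phosphate. The closest known reaction type is the chiral phosphoric acid-catalysed conjugate addition of nucleophiles to ortho-quinone methides generated in situ from ortho-hydroxybenzylic alcohols; what is new is the intramolecular use of a carbamate N–H as the nucleophile. The catalyst acts bifunctionally, its P–OH binding the quinone methide oxygen and its P=O accepting the carbamate N–H, so that nitrogen is delivered to C2' inside the pocket defined by the two triisopropylphenyl groups. The piperidine closes in a 6-exo-trig mode (the attacked C=C is exocyclic to the new ring) and ring A regains its aromaticity, which should make N–C2' formation fast and, at low temperature, irreversible. The C2' stereocentre is controlled by the catalyst alone, because 7 is racemic and its carbinol carbon becomes planar in 8. The step needs N-selectivity over attack by the electron-rich ring of another molecule, which the six-membered tether and high dilution secure, and a single catalyst-binding mode, which the lone free ortho hydroxyl secures (with two free hydroxyls the methide could tautomerise between forms that present opposite faces). It also needs the catalysed path to outrun the uncatalysed racemic closure, which toluene, −30 °C and molecular sieves favour; the carbamate is too weakly basic to quench the acid.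

Step 7
Reactants: 9 methyl (2R)-2-[4-(allyloxy)-2-(benzyloxy)-6-hydroxyphenyl]piperidine-1-carboxylate
Product: 10 methyl (2R)-2-[4-(allyloxy)-2,6-bis(benzyloxy)phenyl]piperidine-1-carboxylate
Conditions: BnBr, K2CO3, DMF, rt
Reagents that add atoms: benzyl bromide, BrCc1ccccc1
Why: Williamson etherification; capping the last ortho phenol restores the symmetry of ring A and removes the hydroxyl through which the piperidine could re-open by retro-aza-Michael elimination, so C2' is locked.

Step 8
Reactants: 10 methyl (2R)-2-[4-(allyloxy)-2,6-bis(benzyloxy)phenyl]piperidine-1-carboxylate
Product: 11 (2R)-2-[4-(allyloxy)-2,6-bis(benzyloxy)phenyl]-1-methylpiperidine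
Conditions: LiAlH4, THF, reflux; H2O/NaOH work-up
Reagents that add atoms: none
Why: Hydride reduction of the carbamate to the N-methyl amine through the iminium ion; C2' is not involved, and allyl and benzyl ethers are inert to LiAlH4.

Step 9
Reactants: 11 (2R)-2-[4-(allyloxy)-2,6-bis(benzyloxy)phenyl]-1-methylpiperidine
Product: 12 3,5-bis(benzyloxy)-4-[(2R)-1-methylpiperidin-2-yl]phenol
Conditions: Pd(PPh3)4 (5 mol %), morpholine, THF, rt
Reagents that add atoms: none
Why: Tsuji–Trost deallylation: zerovalent palladium ionises the allyl aryl ether to a π-allyl complex and morpholine traps the allyl group; benzyl ethers are untouched, and the mildly basic medium keeps the amine unprotonated so that the para-hydroxybenzylic C–N bond has no leaving group.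

Step 10
Reactants: 12 3,5-bis(benzyloxy)-4-[(2R)-1-methylpiperidin-2-yl]phenol; 13 ethyl (R)-3-hydroxy-3-phenylpropanoate
Product: 14 ethyl (3S)-3-{3,5-bis(benzyloxy)-4-[(2R)-1-methylpiperidin-2-yl]phenoxy}-3-phenylpropanoate
Conditions: PPh3, DIAD, toluene, 0 °C → rt
Reagents that add atoms: none
Why: Mitsunobu etherification; the phenoxide displaces the alkoxyphosphonium group by SN2 with inversion, turning the (R)-alcohol into the (S)-aryl ether that becomes C2, and the β-ester disfavours a carbocation pathway that would erode the configuration.

Step 11
Reactants: 14 ethyl (3S)-3-{3,5-bis(benzyloxy)-4-[(2R)-1-methylpiperidin-2-yl]phenoxy}-3-phenylpropanoate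
Product: 15 (3S)-3-{3,5-bis(benzyloxy)-4-[(2R)-1-methylpiperidin-2-yl]phenoxy}-3-phenylpropanoic acid
Conditions: LiOH·H2O, THF–H2O, 0 °C → rt; then HCl to pH 6
Reagents that add atoms: lithium hydroxide, [Li+].[OH-]
Why: Saponification of the ethyl ester; low temperature and the poor leaving-group ability of the electron-rich phenoxide hold back E1cB elimination to the cinnamate, and neither stereocentre is enolisable.

Step 12
Reactants: 15 (3S)-3-{3,5-bis(benzyloxy)-4-[(2R)-1-methylpiperidin-2-yl]phenoxy}-3-phenylpropanoic acid
Product: 17 (2S)-5,7-bis(benzyloxy)-6-[(2R)-1-methylpiperidin-2-yl]-2-phenylchroman-4-one, via mixed trifluoroacetic anhydride 16 (not isolated)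
Conditions: CF3CO2H, CH2Cl2, 0 °C; then (CF3CO)2O, 0 °C → rt; aq. NaHCO3
Reagents that add atoms: none
Why: Intramolecular Friedel–Crafts acylation through the mixed anhydride, closing the six-membered ring C at a position ortho to O1 and activated by both benzyloxy groups; ring A is symmetric, so either free position gives the 6-substituted chromanone, and protonating the amine first prevents N-acylation while C2 and C2' are not touched.

Step 13
Reactants: 17 (2S)-5,7-bis(benzyloxy)-6-[(2R)-1-methylpiperidin-2-yl]-2-phenylchroman-4-one
Product: 18 (2S)-5,7-dihydroxy-6-[(2R)-1-methylpiperidin-2-yl]-2-phenylchroman-4-one (target)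
Conditions: H2 (1 atm), 10% Pd/C, EtOAc–MeOH, AcOH (2 equiv), rt
Reagents that add atoms: none
Why: Hydrogenolysis of the two aryl benzyl ethers, which should cleave faster than the hindered benzylic C2'–N and C2–O1 bonds; acetic acid keeps the amine protonated and the medium non-basic so that ring C does not open to the chalcone.

**Compound list**

1 | 5-aminopentanoic acid | NCCCCC(=O)O | starting material
2 | 5-[(methoxycarbonyl)amino]pentanoic acid | COC(=O)NCCCCC(=O)O | intermediate
3 | phloroglucinol (benzene-1,3,5-triol) | Oc1cc(O)cc(O)c1 | starting material
4 | methyl N-[5-oxo-5-(2,4,6-trihydroxyphenyl)pentyl]carbamate | COC(=O)NCCCCC(=O)c1c(O)cc(O)cc1O | intermediate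
5 | methyl N-{5-[4-(allyloxy)-2,6-dihydroxyphenyl]-5-oxopentyl}carbamate | COC(=O)NCCCCC(=O)c1c(O)cc(OCC=C)cc1O | intermediate
6 | methyl N-{5-[4-(allyloxy)-2-(benzyloxy)-6-hydroxyphenyl]-5-oxopentyl}carbamate | COC(=O)NCCCCC(=O)c1c(O)cc(OCC=C)cc1OCc1ccccc1 | intermediate
7 | methyl N-{5-[4-(allyloxy)-2-(benzyloxy)-6-hydroxyphenyl]-5-hydroxypentyl}carbamate (racemic carbinol) | COC(=O)NCCCCC(O)c1c(O)cc(OCC=C)cc1OCc1ccccc1 | intermediate
8 | methyl N-{5-[4-(allyloxy)-2-(benzyloxy)-6-oxocyclohexa-2,4-dien-1-ylidene]pentyl}carbamate (ortho-quinone methide, not isolated) | COC(=O)NCCCCC=C1C(=O)C=C(OCC=C)C=C1OCc1ccccc1 | intermediate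
9 | methyl (2R)-2-[4-(allyloxy)-2-(benzyloxy)-6-hydroxyphenyl]piperidine-1-carboxylate | COC(=O)N1CCCC[C@@H]1c1c(O)cc(OCC=C)cc1OCc1ccccc1 | intermediate
10 | methyl (2R)-2-[4-(allyloxy)-2,6-bis(benzyloxy)phenyl]piperidine-1-carboxylate | COC(=O)N1CCCC[C@@H]1c1c(OCc2ccccc2)cc(OCC=C)cc1OCc1ccccc1 | intermediate
11 | (2R)-2-[4-(allyloxy)-2,6-bis(benzyloxy)phenyl]-1-methylpiperidine | CN1CCCC[C@@H]1c1c(OCc2ccccc2)cc(OCC=C)cc1OCc1ccccc1 | intermediate
12 | 3,5-bis(benzyloxy)-4-[(2R)-1-methylpiperidin-2-yl]phenol | CN1CCCC[C@@H]1c1c(OCc2ccccc2)cc(O)cc1OCc1ccccc1 | intermediate
13 | ethyl (R)-3-hydroxy-3-phenylpropanoate | CCOC(=O)C[C@@H](O)c1ccccc1 | starting material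
14 | ethyl (3S)-3-{3,5-bis(benzyloxy)-4-[(2R)-1-methylpiperidin-2-yl]phenoxy}-3-phenylpropanoate | CN1CCCC[C@@H]1c1c(OCc2ccccc2)cc(O[C@@H](CC(=O)OCC)c2ccccc2)cc1OCc1ccccc1 | intermediate
15 | (3S)-3-{3,5-bis(benzyloxy)-4-[(2R)-1-methylpiperidin-2-yl]phenoxy}-3-phenylpropanoic acid | CN1CCCC[C@@H]1c1c(OCc2ccccc2)cc(O[C@@H](CC(=O)O)c2ccccc2)cc1OCc1ccccc1 | intermediate
16 | (3S)-3-{3,5-bis(benzyloxy)-4-[(2R)-1-methylpiperidin-2-yl]phenoxy}-3-phenylpropanoic trifluoroacetic anhydride (present as its ammonium trifluoroacetate, not isolated) | CN1CCCC[C@@H]1c1c(OCc2ccccc2)cc(O[C@@H](CC(=O)OC(=O)C(F)(F)F)c2ccccc2)cc1OCc1ccccc1 | intermediate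
17 | (2S)-5,7-bis(benzyloxy)-6-[(2R)-1-methylpiperidin-2-yl]-2-phenylchroman-4-one | CN1CCCC[C@@H]1c1c(OCc3ccccc3)cc2c(c1OCc1ccccc1)C(=O)C[C@@H](c1ccccc1)O2 | intermediate
18 | (2S)-5,7-dihydroxy-6-[(2R)-1-methylpiperidin-2-yl]-2-phenylchroman-4-one | CN1CCCC[C@@H]1c1c(O)cc2c(c1O)C(=O)C[C@@H](c1ccccc1)O2 | target

**Step count and least certain steps**

Total step count: 13. Longest linear sequence: 13 steps (1 → 18); 3 and 13 enter as purchased materials in steps 2 and 10.

Step 6 (key step).
- What may go wrong: poor enantioface discrimination. The cation is so stabilised by three oxygen donors that closure may occur outside the chiral ion pair or without the catalyst. Intermolecular C-alkylation of another electron-rich ring is a second risk if dilution is insufficient.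
- Fallback (known chemistry), from 7 to 11: 7 is closed without stereocontrol by an achiral Brønsted acid (diphenyl phosphate, CH2Cl2, 0 °C), an acid-catalysed substitution of an activated benzylic alcohol by a carbamate. This gives racemic methyl 2-[4-(allyloxy)-2-(benzyloxy)-6-hydroxyphenyl]piperidine-1-carboxylate F1. Benzylation as in step 7 gives racemic methyl 2-[4-(allyloxy)-2,6-bis(benzyloxy)phenyl]piperidine-1-carboxylate F2. LiAlH4 reduction as in step 8 gives racemic 2-[4-(allyloxy)-2,6-bis(benzyloxy)phenyl]-1-methylpiperidine F3. The enantiomers of this basic amine are separated by preparative chromatography on a chiral stationary phase; the (R)-enantiomer is 11, where the route is rejoined.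

Step 5.
- What may go wrong: over-reduction, because under the basic hydride conditions the phenoxide can expel the benzylic oxygen and the resulting quinone methide takes up a second hydride. Premature uncatalysed cyclisation during work-up is also possible.
- Fallback, from 6 to 7: the chelated phenol of 6 is silylated (TBSOTf, 2,6-lutidine) to methyl N-{5-[4-(allyloxy)-2-(benzyloxy)-6-[(tert-butyldimethylsilyl)oxy]phenyl]-5-oxopentyl}carbamate F4. Borohydride reduction gives methyl N-{5-[4-(allyloxy)-2-(benzyloxy)-6-[(tert-butyldimethylsilyl)oxy]phenyl]-5-hydroxypentyl}carbamate F5, which has no free phenol and cannot form a quinone methide. A silyl shift to the alkoxide would be harmless, since both isomers give the same product on desilylation. Buffered fluoride (Bu4NF/AcOH, THF, −20 °C) releases 7 immediately before step 6.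

Step 12.
- What may go wrong: acid-induced ionisation of the C2'–N bond, with loss of configuration at C2' through a trialkoxybenzylic cation, or acylation at nitrogen if protonation is incomplete.
- Fallback, from 15 to 17: the trifluoroacetate salt of 15 is brominated at the free position ortho to the ether oxygen (NBS, MeCN, −20 °C) to (3S)-3-{3,5-bis(benzyloxy)-2-bromo-4-[(2R)-1-methylpiperidin-2-yl]phenoxy}-3-phenylpropanoic acid F6. Parham cyclisation (n-BuLi, THF, −78 °C: carboxylate formation, bromine–lithium exchange, attack of the aryllithium on the lithium carboxylate) then gives 17 on work-up, with no acid involved.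

Step 13.
- What may go wrong: over-hydrogenolysis (cleavage of the benzylic C2–O1 or C2'–N bond, or reduction of the ketone), and ring opening to the chalcone during a non-acidic isolation, with loss of C2 configuration and 6-to-8 migration. The free base should be liberated cold and not heated.
- Fallback, from 17 to 18: the mode of cleavage is changed from reductive to Lewis-acid dealkylation with BCl3 and pentamethylbenzene as benzyl-cation scavenger (CH2Cl2, −78 °C). This fallback makes no new compound (F0).

**Further compounds**

F1 | step 6 | methyl 2-[4-(allyloxy)-2-(benzyloxy)-6-hydroxyphenyl]piperidine-1-carboxylate (racemic) | COC(=O)N1CCCCC1c1c(O)cc(OCC=C)cc1OCc1ccccc1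
F2 | step 6 | methyl 2-[4-(allyloxy)-2,6-bis(benzyloxy)phenyl]piperidine-1-carboxylate (racemic) | COC(=O)N1CCCCC1c1c(OCc2ccccc2)cc(OCC=C)cc1OCc1ccccc1
F3 | step 6 | 2-[4-(allyloxy)-2,6-bis(benzyloxy)phenyl]-1-methylpiperidine (racemic) | CN1CCCCC1c1c(OCc2ccccc2)cc(OCC=C)cc1OCc1ccccc1
F4 | step 5 | methyl N-{5-[4-(allyloxy)-2-(benzyloxy)-6-[(tert-butyldimethylsilyl)oxy]phenyl]-5-oxopentyl}carbamate | COC(=O)NCCCCC(=O)c1c(O[Si](C)(C)C(C)(C)C)cc(OCC=C)cc1OCc1ccccc1
F5 | step 5 | methyl N-{5-[4-(allyloxy)-2-(benzyloxy)-6-[(tert-butyldimethylsilyl)oxy]phenyl]-5-hydroxypentyl}carbamate (racemic) | COC(=O)NCCCCC(O)c1c(O[Si](C)(C)C(C)(C)C)cc(OCC=C)cc1OCc1ccccc1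
F6 | step 12 | (3S)-3-{3,5-bis(benzyloxy)-2-bromo-4-[(2R)-1-methylpiperidin-2-yl]phenoxy}-3-phenylpropanoic acid | CN1CCCC[C@@H]1c1c(OCc2ccccc2)cc(O[C@@H](CC(=O)O)c2ccccc2)c(Br)c1OCc1ccccc1
F0 | step 13 | none | none
A1 | alternative 1 | (1S)-3-{2,4-bis(benzyloxy)-6-bromo-3-[(2R)-1-methylpiperidin-2-yl]phenyl}-3-[(tert-butyldimethylsilyl)oxy]-1-phenylpropan-1-ol (both C3 epimers) | CN1CCCC[C@@H]1c1c(OCc3ccccc3)cc(Br)c(c1OCc1ccccc1)C(O[Si](C)(C)C(C)(C)C)C[C@H](O)c1ccccc1
A2 | alternative 1 | (2S)-5,7-bis(benzyloxy)-4-[(tert-butyldimethylsilyl)oxy]-6-[(2R)-1-methylpiperidin-2-yl]-2-phenylchroman (both C4 epimers) | CN1CCCC[C@@H]1c1c(OCc3ccccc3)cc2c(c1OCc1ccccc1)C(O[Si](C)(C)C(C)(C)C)C[C@@H](c1ccccc1)O2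
A3 | alternative 2 | (S)-N-[(E)-2,6-bis(benzyloxy)-4-bromobenzylidene]-2-methylpropane-2-sulfinamide | CC(C)(C)[S@](=O)/N=C/c1c(OCc2ccccc2)cc(Br)cc1OCc1ccccc1
A4 | alternative 2 | (2R)-2-[2,6-bis(benzyloxy)-4-bromophenyl]-1-[(S)-tert-butanesulfinyl]piperidine | CC(C)(C)[S@](=O)N1CCCC[C@@H]1c1c(OCc2ccccc2)cc(Br)cc1OCc1ccccc1
A5 | alternative 3 | (3S)-3-{3,5-bis(benzyloxy)-4-[(2R)-1-methylpiperidin-2-yl]phenoxy}-3-phenylpropanoic acid (identical with 15) | CN1CCCC[C@@H]1c1c(OCc2ccccc2)cc(O[C@@H](CC(=O)O)c2ccccc2)cc1OCc1ccccc1
A6 | alternative 3 | (2S)-5,7-bis(benzyloxy)-6-[(2R)-1-methylpiperidin-2-yl]-2-phenylchroman-4-one (identical with 17) | CN1CCCC[C@@H]1c1c(OCc3ccccc3)cc2c(c1OCc1ccccc1)C(=O)C[C@@H](c1ccccc1)O2
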